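A direct plan would close the central ring B last by a chromium carbene benzannulation: the aryloxy(2-ethoxyvinyl)carbene complex A1 (ring A on the carbene oxygen, made from Cr(CO)6) and the aryl ethynyl ether A2 (ring C) would be heated to give the hepta-O-alkyl phenol A3, and BBr3 would then remove the alkyl groups.
Its weakest steps would be:
- The benzannulation of A1 with A2. An aryloxycarbene with a donor on the vinyl terminus and an ynol ether as the alkyne is an untested combination. Cyclopentannulation, cyclobutenone or furan formation and oligomerisation of A2 would compete, and stoichiometric chromium would be spent on it.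
- The phenolysis that makes A1. A di-ortho-substituted phenol would have to attack a thermally labile acetoxycarbene at −40 °C, after a cis-vinyllithium addition to Cr(CO)6, so a fragile complex is reached through two delicate operations.
- The run-up to A2. A dichlorovinyl ether elimination would give a terminal aryl ynol ether that polymerises and hydrates easily. Four of six steps would only prepare partners for building a 1,2,3,5-tetraoxygenated benzene ring that can be bought with that pattern in place.

**Retrosynthetic overview**
Ring B is bought as 3-bromo-4,5-dimethoxybenzaldehyde: C–Br takes ring C by Ullmann coupling, CHO becomes the second ether oxygen by Baeyer–Villiger oxidation.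
Ring A (benzene-1,3,5-triol with the ether oxygen on C2, flanked by the hydroxyls on C1 and C3) is not coupled but grown on that oxygen. Its 1,3,5-oxygen pattern is that of a folded triketide.
The oxygen is alkylated on a primary carbon, the chain is extended to a 6-aryloxy-3,5-dioxohexanoate, and a Claisen cyclisation closes ring A (bond C1–C2) last.
This avoids chromium, the ynol ether and any diaryl ether coupling at a di-ortho-substituted carbon; ring A emerges with its three hydroxyls free.

Key step: step 5

Remark: the rings are lettered A (2,4,6-trihydroxyphenyl), B (central benzene-1,2-diol) and C (3,4,5-trihydroxyphenyl). The target has no stereocentre. Compounds 1, 2, 6 and 8 are assumed to be catalogue chemicals.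

**Step 1**
Reactants: 1 3,4,5-trimethoxyphenol; 2 3-bromo-4,5-dimethoxybenzaldehyde
Product: 3 3,4-dimethoxy-5-(3,4,5-trimethoxyphenoxy)benzaldehyde
Conditions: CuI (10 mol %), N,N-dimethylglycine·HCl (30 mol %), Cs2CO3, 1,4-dioxane, 90 °C, Ar
Reagents that add atoms: none
Why: Copper-catalysed Ullmann diaryl ether synthesis; the unhindered, electron-rich phenoxide of 1 should couple at the C–Br bond of 2, whose single ortho methoxy group and meta formyl group are tolerated, and neither partner can enolise.

**Step 2**
Reactants: 3 3,4-dimethoxy-5-(3,4,5-trimethoxyphenoxy)benzaldehyde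
Product: 5 3,4-dimethoxy-5-(3,4,5-trimethoxyphenoxy)phenol, via aryl formate 4 (not isolated)
Conditions: mCPBA, CH2Cl2, 0 °C to rt; aq. NaHCO3 wash; K2CO3 (cat.), MeOH, rt
Reagents that add atoms: 3-chloroperoxybenzoic acid (mCPBA), OOC(=O)c1cccc(Cl)c1
Why: Baeyer–Villiger oxidation of an electron-rich benzaldehyde (Dakin-type); the para methoxy group should favour aryl over hydride migration, as with 3,4,5-trimethoxybenzaldehyde, and formate 4 is cleaved by mild methanolysis.

**Step 3**
Reactants: 5 3,4-dimethoxy-5-(3,4,5-trimethoxyphenoxy)phenol; 6 methyl bromoacetate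
Product: 7 methyl 2-[3,4-dimethoxy-5-(3,4,5-trimethoxyphenoxy)phenoxy]acetate
Conditions: K2CO3, acetone, reflux
Reagents that add atoms: none
Why: Williamson ether synthesis; SN2 attack of the phenoxide on the α-bromo ester places the oxygen that will later be flanked by two ortho hydroxyl groups on an unhindered primary carbon.

**Step 4**
Reactants: 7 methyl 2-[3,4-dimethoxy-5-(3,4,5-trimethoxyphenoxy)phenoxy]acetate; 8 methyl acetoacetate
Product: 10 methyl 6-[3,4-dimethoxy-5-(3,4,5-trimethoxyphenoxy)phenoxy]-3,5-dioxohexanoate, via acetoacetate dianion 9 (not isolated)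
Conditions: 8 (2.5 equiv), NaH then n-BuLi, THF, 0 °C; 7, −78 to 0 °C; 1 M HCl, 0 °C
Reagents that add atoms: none
Why: Claisen acylation of the acetoacetate dianion at its terminal (γ) carbon by the activated α-aryloxy ester, a standard chain extension to 3,5-dioxo esters; excess 9 is used because the 1,3-diketone product consumes a second equivalent of base.

**Step 5**
Reactants: 10 methyl 6-[3,4-dimethoxy-5-(3,4,5-trimethoxyphenoxy)phenoxy]-3,5-dioxohexanoate
Product: 12 2-[3,4-dimethoxy-5-(3,4,5-trimethoxyphenoxy)phenoxy]benzene-1,3,5-triol, via cyclohexane-1,3,5-trione 11 (not isolated)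
Conditions: KOtBu (3 equiv), THF (0.02 M), 0 to 60 °C, Ar; 1 M HCl, 0 °C
Reagents that add atoms: none
Why: KOtBu deprotonates C4 and then, reversibly, C6 (the OCH2 carbon, made more acidic by its aryloxy group), and the terminal carbon of this 4,6-dianion attacks the ester carbonyl C1; loss of methoxide gives the 2-aryloxycyclohexane-1,3,5-trione 11, which tautomerises at once to the phloroglucinol salt, an aromatic sink that makes the condensation irreversible. The closest known reaction type is the Claisen (Dieckmann-type) cyclisation of 3,5-dioxoalkanoates to phloroglucinols and of 3,5,7-triketo esters to acylphloroglucinols, the polyketide folding by which phloroglucinol itself arises in nature. Ring A is the only ring formed, by 6-exo-trig C-acylation that makes the bond between C2 (the ether carbon) and C1 of ring A, and no stereocentre arises because 11 aromatises. The step needs C-acylation to beat O-acylation by the C5 enolate oxygen (which would give a 6-(aryloxymethyl)-4-hydroxy-2-pyrone); a dianion reacts with esters at its terminal carbon, as 1,3-diketone dianions do, and the aprotic medium keeps that carbanion available. A six-carbon chain has no aldol mode to a six-membered ring, so no resorcinol can form, and the unproductive 2,4-dianion (ester masked as its enolate) should return to the 4,6-dianion by proton transfer through tert-butanol. The aryl methyl ethers and the diaryl ether are inert to tert-butoxide, and dilution and argon guard against intermolecular condensation and air oxidation of the phloroglucinol salt.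

**Step 6**
Reactants: 12 2-[3,4-dimethoxy-5-(3,4,5-trimethoxyphenoxy)phenoxy]benzene-1,3,5-triol
Product: 13 3-(3,4,5-trihydroxyphenoxy)-5-(2,4,6-trihydroxyphenoxy)benzene-1,2-diol (CNP0216308.0)
Conditions: BBr3 (excess), CH2Cl2, −78 °C to rt, Ar; H2O, 0 °C
Reagents that add atoms: none
Why: Lewis acid dealkylation of aryl methyl ethers; bromide attacks each O-methyl carbon of the boron-bound ethers, the three hydroxyl groups of ring A are held as aryl borates meanwhile, and the two diaryl ether bonds offer no sp3 carbon for attack.

**Compound list**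
1 | 3,4,5-trimethoxyphenol | COc1cc(O)cc(OC)c1OC | starting material
2 | 3-bromo-4,5-dimethoxybenzaldehyde | COc1cc(C=O)cc(Br)c1OC | starting material
3 | 3,4-dimethoxy-5-(3,4,5-trimethoxyphenoxy)benzaldehyde | COc1cc(C=O)cc(Oc2cc(OC)c(OC)c(OC)c2)c1OC | intermediate
4 | 3,4-dimethoxy-5-(3,4,5-trimethoxyphenoxy)phenyl formate | COc1cc(OC=O)cc(Oc2cc(OC)c(OC)c(OC)c2)c1OC | intermediate
5 | 3,4-dimethoxy-5-(3,4,5-trimethoxyphenoxy)phenol | COc1cc(O)cc(Oc2cc(OC)c(OC)c(OC)c2)c1OC | intermediate
6 | methyl bromoacetate | COC(=O)CBr | starting material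
7 | methyl 2-[3,4-dimethoxy-5-(3,4,5-trimethoxyphenoxy)phenoxy]acetate | COC(=O)COc1cc(OC)c(OC)c(Oc2cc(OC)c(OC)c(OC)c2)c1 | intermediate
8 | methyl acetoacetate | CC(=O)CC(=O)OC | starting material
9 | lithium sodium dianion of methyl acetoacetate (2,4-diide) | [Li+].[Na+].[CH2-]C(=O)[CH-]C(=O)OC | intermediate
10 | methyl 6-[3,4-dimethoxy-5-(3,4,5-trimethoxyphenoxy)phenoxy]-3,5-dioxohexanoate | COC(=O)CC(=O)CC(=O)COc1cc(OC)c(OC)c(Oc2cc(OC)c(OC)c(OC)c2)c1 | intermediate
11 | 2-[3,4-dimethoxy-5-(3,4,5-trimethoxyphenoxy)phenoxy]cyclohexane-1,3,5-trione | O=C1CC(=O)C(Oc2cc(OC)c(OC)c(Oc3cc(OC)c(OC)c(OC)c3)c2)C(=O)C1 | intermediate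
12 | 2-[3,4-dimethoxy-5-(3,4,5-trimethoxyphenoxy)phenoxy]benzene-1,3,5-triol | COc1cc(Oc2c(O)cc(O)cc2O)cc(Oc2cc(OC)c(OC)c(OC)c2)c1OC | intermediate
13 | 3-(3,4,5-trihydroxyphenoxy)-5-(2,4,6-trihydroxyphenoxy)benzene-1,2-diol (CNP0216308.0) | Oc1cc(O)c(Oc2cc(O)c(O)c(Oc3cc(O)c(O)c(O)c3)c2)c(O)c1 | target

Total step count: 6. Longest linear sequence: 6 steps.

**Steps most likely to fail**

Step 5 (key cyclisation). Lactonisation through the enolate oxygen to a 4-hydroxy-2-pyrone, or retro-Claisen cleavage of the diketone, may outrun the carbon–carbon ring closure. The fallback gives up the ring construction and sets out from phenol 5. Copper-catalysed Ullmann coupling with commercial 2-iodo-1,3,5-trimethoxybenzene (CuI, picolinic acid, K3PO4, DMSO, 100 °C) should give the octamethyl ether 1,2-dimethoxy-3-(3,4,5-trimethoxyphenoxy)-5-(2,4,6-trimethoxyphenoxy)benzene F1. BBr3 under the conditions of step 6 should then cleave all eight methyl ethers, which returns to the route at the target 13.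

Step 4 (dianion acylation). Proton transfer from the acidic OCH2 group of ester 7 to the dianion may quench both partners before acylation. The fallback sets out from phenol 5 and uses a masked acetoacetate and a non-enolising acyl donor. Alkylation with 2-chloro-N-methoxy-N-methylacetamide (K2CO3, DMF) should give the Weinreb amide 2-[3,4-dimethoxy-5-(3,4,5-trimethoxyphenoxy)phenoxy]-N-methoxy-N-methylacetamide F2, whose chelated tetrahedral adduct holds back the acidic diketone until work-up. Acylation of the lithium dienolate of 2,2,6-trimethyl-4H-1,3-dioxin-4-one (LiN(iPr)2, THF, −78 °C) should give the keto-dioxinone 6-{3-[3,4-dimethoxy-5-(3,4,5-trimethoxyphenoxy)phenoxy]-2-oxopropyl}-2,2-dimethyl-4H-1,3-dioxin-4-one F3. Heating in toluene with methanol at 110 °C should release acetone by retro-(4+2) fragmentation, and the acylketene 6-[3,4-dimethoxy-5-(3,4,5-trimethoxyphenoxy)phenoxy]hex-1-ene-1,3,5-trione F4 is trapped by methanol, which returns to the route at 10.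

Step 1 (Ullmann coupling). Oxidative addition at the bromide next to a methoxy group may be slow, so that protodebromination and base-induced disproportionation of the aldehyde take over at the temperature needed. The fallback sets out from bromide 2 and changes the coupling to an oxidative one at room temperature. Palladium-catalysed borylation (Pd(OAc)2, XPhos, B2(OH)4, KOAc, EtOH, 80 °C) should give (5-formyl-2,3-dimethoxyphenyl)boronic acid F5. Chan–Lam coupling of F5 with phenol 1 (Cu(OAc)2, pyridine, 4 Å molecular sieves, CH2Cl2, air, rt) should then return to the route at 3.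

**Further compounds**
F1 | step 5 | 1,2-dimethoxy-3-(3,4,5-trimethoxyphenoxy)-5-(2,4,6-trimethoxyphenoxy)benzene | COc1cc(OC)c(Oc2cc(OC)c(OC)c(Oc3cc(OC)c(OC)c(OC)c3)c2)c(OC)c1
F2 | step 4 | 2-[3,4-dimethoxy-5-(3,4,5-trimethoxyphenoxy)phenoxy]-N-methoxy-N-methylacetamide | CON(C)C(=O)COc1cc(OC)c(OC)c(Oc2cc(OC)c(OC)c(OC)c2)c1
F3 | step 4 | 6-{3-[3,4-dimethoxy-5-(3,4,5-trimethoxyphenoxy)phenoxy]-2-oxopropyl}-2,2-dimethyl-4H-1,3-dioxin-4-one | CC1(C)OC(=O)C=C(CC(=O)COc2cc(OC)c(OC)c(Oc3cc(OC)c(OC)c(OC)c3)c2)O1
F4 | step 4 | 6-[3,4-dimethoxy-5-(3,4,5-trimethoxyphenoxy)phenoxy]hex-1-ene-1,3,5-trione | O=C=CC(=O)CC(=O)COc1cc(OC)c(OC)c(Oc2cc(OC)c(OC)c(OC)c2)c1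
F5 | step 1 | (5-formyl-2,3-dimethoxyphenyl)boronic acid | COc1cc(C=O)cc(B(O)O)c1OC
A1 | direct plan | pentacarbonyl[(Z)-3-ethoxy-1-(2,4,6-trimethoxyphenoxy)prop-2-enylidene]chromium | CCO/C=C\C(Oc1c(OC)cc(OC)cc1OC)=[Cr](=C=O)(=C=O)(=C=O)(=C=O)=C=O
A2 | direct plan | 5-(ethynyloxy)-1,2,3-trimethoxybenzene | C#COc1cc(OC)c(OC)c(OC)c1
A3 | direct plan | 2-ethoxy-4-(2,4,6-trimethoxyphenoxy)-6-(3,4,5-trimethoxyphenoxy)phenol | CCOc1cc(Oc2c(OC)cc(OC)cc2OC)cc(Oc2cc(OC)c(OC)c(OC)c2)c1O
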